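Remark on the chemistry: flavan numbering (O1, C2, C3, C4, C4a, C5–C8, C8a; ring B primed) is used for all intermediates, including the open-chain ones. TBS is tert-butyldimethylsilyl and MOM is methoxymethyl. The descriptor 4β is read from the SMILES as (4S), that is, the 3,4-cis diol.

## Analysis of the target

Target 22 is a flavan-3,4-diol. Ring A is a fully differentiated phloroglucinol-type benzene (5-OMe, 7-OH, 8-prenyl), ring C is a dihydropyran with three contiguous stereocentres, and ring B is a 4-hydroxyphenyl group on C2. The configuration is (2R,3S,4S): the aryl group at C2 and the hydroxyl at C3 are trans, and the hydroxyls at C3 and C4 are cis. Three groups limit the reagents that can be used: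

- The C4 hydroxyl is benzylic to an arene with oxygen at C5, C7 and C8a, so it ionises readily in acid.
- The O1–C2 bond is a para-hydroxybenzylic ether that can open to a quinone methide under base.
- The prenyl alkene is electron-rich, reacts with electrophilic oxidants, and in strong acid adds the flanking phenols.

The synthesis therefore has to bring in the C3 oxygen and all three stereocentres under mild, non-electrophilic conditions, and has to place OMe, OH and prenyl unambiguously on ring A. The plan rests on one feature: C4 carries a hydroxyl directly next to C3 and C2. If ring C is opened at O1–C2, C4 is a secondary allylic alcohol flanked by a C2=C3 styrene-type alkene. That hydroxyl can bind a Ti(OiPr)4/tartrate catalyst and deliver oxygen to C2=C3 alone, whereas the prenyl alkene has no such handle. The erythro epoxy alcohol so formed already holds the cis-3,4 relationship, and opening it at C2 by the C8a oxygen with inversion gives the 2,3-trans ring.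

## Retrosynthetic reasoning

**22 from 21.** The phenols at C7 and C4' are unmasked last from the bis-TBS ether 21. Silyl ethers are chosen because buffered fluoride is neither acidic enough to ionise C4 nor basic enough to open ring C.

**21 from 20 (cut O1–C2).** C2 is the only ring C position where a C–O bond can be made by substitution with a predictable course, because it is benzylic to ring B. With an epoxide as the leaving group the C3 oxygen is in place at the same time. Forward, the C8a phenol of 20 must open the trans-epoxide at C2 (6-endo) with inversion. The silyl group on ring B is kept during this step so that the opening is not a free quinone-methide ionisation.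

**20 from 19 (protecting group at O8a).** The C8a oxygen has to be freed in the presence of two aryl silyl ethers, an acid-sensitive epoxide and the C4 carbinol. A trialkylsilyl ether here would sit between the prenyl group and the carbinol carbon and be more hindered than the two silyl ethers it must be distinguished from. Fluoride or base would not discriminate reliably, and acid is excluded. The oxygen is therefore carried as an allyl ether in 19 and removed by zerovalent palladium under near-neutral conditions.

**19 from 18 (cut both epoxide C–O bonds).** Removing the epoxide oxygen gives the (R,E)-allylic alcohol 18. This is the point where the C4 hydroxyl is used: Sharpless asymmetric epoxidation in the matched sense must oxidise C2=C3 from one face, erythro to C4, and leave the prenyl and allyl alkenes alone. Any other oxidant for C2=C3 would have to compete with the more electron-rich prenyl alkene.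

**18 from 10 and 15 (cut C3–C4).** This separates a ring A aldehyde 10 from a ring B alkyne 15, so the two halves are made independently. Forward, syn-hydrometalation of 15 fixes the E geometry (via 16 and 17), and a ligand-controlled alkenylzinc addition to 10 sets C4. A chalcone reduction was not chosen because a ketone flanked by a di-ortho-substituted aryl group and a styryl group offers a reducing catalyst little steric distinction.

**10 from 9 and 8 (protecting-group pattern).** In the dihydroxy aldehyde 8 the two phenols differ: the one para to the formyl group is free, the ortho one is hydrogen-bonded to the carbonyl. The first is silylated selectively (9) and the second allylated (10).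

**8 from 7, 5, 2, 1 and 3 (ring A substitution).** 5-Methoxyresorcinol 1 is symmetric. In its bis-MOM ether 2 the position between the two acetal oxygens is the preferred site of directed metalation (aryllithium 4), so prenyl bromide 3 enters para to the methoxy group (5). The two remaining ring positions of 5 are then equivalent, so a second metalation (aryllithium 6) and formylation can give only aldehyde 7. The MOM groups are needed for the metalations but cannot be carried to the end, because their removal needs acid. They are exchanged at the robust aldehyde stage (8).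

**15 from 13, 12 and 11.** The alkyne comes from 4-hydroxybenzaldehyde 11 by silylation (12) and Corey–Fuchs homologation through dibromoalkene 13 and acetylide 14.

## Alternatives that were turned down

**Alternative 1: ring A annulated onto a chiral pyranone.**
- Disconnection: ring A is removed altogether by cutting C8–C8a and C4a–C5. This leaves the enantiopure bromo-dihydropyranone A2, which carries C2 and C3, and the open-chain bis(silyloxy) diene A1, which carries the prenyl group and the future C5 methoxy carbon.
- Forward key step: [4+2] addition of A1 across C4a=C8a of A2, then loss of HBr and silanol, to give the flavanone A3 with ring A aromatised.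
- For: the ring A pattern follows from the polarity of the diene, with no directed metalation and no protecting-group exchange, and the 7-OH emerges free. C2 and C3 come in as a configurationally robust 2,3-trans unit. On ring A regiochemistry and step count this alternative is stronger than the chosen route, which spends six steps there.
- Against: A2 needs its own enantioselective multistep synthesis. A diene substituted at its nucleophilic terminus adds less readily. The basic aromatisation conditions can also eliminate the C3 silyloxy group α to the ketone. Above all, C4 arrives as a ketone: the 4β alcohol must come from a late reduction that delivers the pseudoaxial hydroxyl cis to the C3 oxygen, next to the peri 5-methoxy group, and nothing in A3 guarantees that face.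
- Comparison: the chosen strategy fixes C4 first under catalyst control and then uses it to set C3 and C2, so no stereocentre is left to a substrate-dependent reduction.

**Alternative 2: alkoxy ortho-quinone methide hetero-Diels–Alder.**
- Disconnection: O1–C2 and C3–C4 are cut together. Ring C comes from the 4-methoxy ortho-quinone methide A4, generated from salicylaldehyde 9 with an orthoformate under a chiral phosphoric acid, and the (E)-enol acetate A5 of ring B.
- Forward key step: inverse-demand hetero-Diels–Alder addition to give A6, the 3-O-acetyl-4-O-methyl bis-silyl ether of the target.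
- For: it is the shortest and most convergent plan, closing ring C and setting up to three stereocentres in one step from a compound the chosen route also makes. On step economy it is clearly stronger.
- Against: the dienophile is polarised in opposite senses by its acetoxy and aryl groups, so the regiochemistry depends on the silyloxyphenyl group outweighing the enol ester. Enantio- and diastereocontrol for a 2,6-dioxygenated, prenyl-flanked quinone methide with an enol ester has no close analogy to lean on. The prenyl alkene and phenol are exposed to Brønsted acid. C4 emerges as a methyl ether, which must be exchanged for hydroxyl by solvolysis through the C4 cation, the very ionisation that makes the target fragile, and the C4 configuration is decided only then.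
- Comparison: the chosen route is longer, but each stereocentre has its own control element and C4 has the right oxidation level and configuration from the start.

**Alternative 3: ring B quinone methide recaptured by the ring A phenoxide.**
- Disconnection: O1–C2, as in the chosen route, but from the acyclic precursor A7 with an acetate at C2, a cyclic carbonate across the C3 and C4 oxygens, and silylated phenols.
- Forward key step: fluoride frees the phenoxides, the ring B phenoxide expels acetate to give the para-quinone methide A8, and the C8a phenoxide adds to C2 to give the carbonate A9 of the target.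
- For: ring closure and phenol deprotection happen in one operation without acid, and the carbonate protects the labile C4 oxygen and locks the cis-diol. On acid exposure of C4 it is stronger than the chosen acid-promoted closure.
- Against: C2 is formed by addition to a planar quinone methide, so the 2,3-trans outcome depends on conformational preference and not on a stereospecific event. The cis-3,4-diol of A7 must come from a separate alkene oxidation in a molecule that contains the more electron-rich prenyl alkene, so the chemoselectivity problem returns without a directing group. The C8a phenoxide can also expel the C4 carbonate oxygen. The carbonate must finally be hydrolysed with base on a compound whose O1–C2 bond is base-labile.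
- Comparison: the chosen route makes the same bond by inversion at a defined epoxide and solves chemoselectivity through the C4 hydroxyl. The quinone-methide closure is kept only as the fallback for step 13.

Key step: step 11

## Route

Step 1
Reactants: 1 5-methoxyresorcinol
Product: 2 1-methoxy-3,5-bis(methoxymethoxy)benzene
Conditions: MOMCl (2.5 equiv), iPr2NEt, CH2Cl2, 0 °C → rt
Reagents that add atoms: chloromethyl methyl ether, COCCl
Why: Double O-alkylation of the two equivalent phenols gives the bis-acetal; the MOM ethers are the directing groups for both metalations that follow.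

Step 2
Reactants: 2 1-methoxy-3,5-bis(methoxymethoxy)benzene; 3 prenyl bromide (1-bromo-3-methylbut-2-ene)
Product: 5 5-methoxy-1,3-bis(methoxymethoxy)-2-(3-methylbut-2-en-1-yl)benzene, via aryllithium 4 (not isolated)
Conditions: n-BuLi, THF, 0 °C; then 3, −78 °C → rt
Reagents that add atoms: none
Why: Directed ortho-metalation should occur at the position flanked by both chelating MOM ethers, which direct more strongly than methoxy, and the aryllithium is alkylated at the primary allylic carbon of 3 (SN2). The prenyl group thus ends up para to the methoxy group, as C8 is to C5 in the target.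

Step 3
Reactants: 5 5-methoxy-1,3-bis(methoxymethoxy)-2-(3-methylbut-2-en-1-yl)benzene
Product: 7 6-methoxy-2,4-bis(methoxymethoxy)-3-(3-methylbut-2-en-1-yl)benzaldehyde, via aryllithium 6 (not isolated)
Conditions: n-BuLi, TMEDA, THF, −20 → 0 °C; DMF; aq. NH4Cl
Reagents that add atoms: N,N-dimethylformamide, CN(C)C=O
Why: A second directed ortho-metalation takes one of the two remaining ring positions, which are equivalent by symmetry and each flanked by a MOM ether and the methoxy group, so only one aldehyde can form; formylation of the aryllithium with a formamide is standard.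

Step 4
Reactants: 7 6-methoxy-2,4-bis(methoxymethoxy)-3-(3-methylbut-2-en-1-yl)benzaldehyde
Product: 8 2,4-dihydroxy-6-methoxy-3-(3-methylbut-2-en-1-yl)benzaldehyde
Conditions: HCl (3 M aq.), MeOH, rt
Reagents that add atoms: none
Why: Acid-catalysed transacetalisation to methanol removes both MOM groups at a stage where the electron-poor aldehyde is not ionisable; short exposure at room temperature is chosen to keep the phenols from adding to the prenyl alkene.

Step 5
Reactants: 8 2,4-dihydroxy-6-methoxy-3-(3-methylbut-2-en-1-yl)benzaldehyde
Product: 9 4-[(tert-butyldimethylsilyl)oxy]-2-hydroxy-6-methoxy-3-(3-methylbut-2-en-1-yl)benzaldehyde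
Conditions: TBSCl (1.05 equiv), imidazole, CH2Cl2, 0 °C
Reagents that add atoms: tert-butyldimethylsilyl chloride, CC(C)(C)[Si](C)(C)Cl
Why: Selective silylation: the hydroxyl para to the formyl group is free and more acidic, whereas the ortho hydroxyl is tied up in a hydrogen bond to the carbonyl and shielded on both sides.

Step 6
Reactants: 9 4-[(tert-butyldimethylsilyl)oxy]-2-hydroxy-6-methoxy-3-(3-methylbut-2-en-1-yl)benzaldehyde
Product: 10 2-(allyloxy)-4-[(tert-butyldimethylsilyl)oxy]-6-methoxy-3-(3-methylbut-2-en-1-yl)benzaldehyde
Conditions: allyl alcohol, PPh3, DIAD, THF, 0 °C → rt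
Reagents that add atoms: allyl alcohol, C=CCO
Why: Mitsunobu etherification of the acidic salicylaldehyde-type phenol with a primary allylic alcohol; it avoids carbonate bases that could cleave or transfer the aryl silyl ether para to the aldehyde.

Step 7
Reactants: 11 4-hydroxybenzaldehyde
Product: 12 4-[(tert-butyldimethylsilyl)oxy]benzaldehyde
Conditions: TBSCl, imidazole, DMF, rt
Reagents that add atoms: tert-butyldimethylsilyl chloride, CC(C)(C)[Si](C)(C)Cl
Why: Routine silylation of a phenol; the same silyl group as on ring A allows one final deprotection.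

Step 8
Reactants: 12 4-[(tert-butyldimethylsilyl)oxy]benzaldehyde
Product: 13 tert-butyl[4-(2,2-dibromovinyl)phenoxy]dimethylsilane
Conditions: CBr4, PPh3, CH2Cl2, 0 °C
Reagents that add atoms: carbon tetrabromide, BrC(Br)(Br)Br
Why: First stage of the Corey–Fuchs homologation, a Wittig-type dibromo-olefination under neutral conditions that leave the aryl silyl ether intact.

Step 9
Reactants: 13 tert-butyl[4-(2,2-dibromovinyl)phenoxy]dimethylsilane
Product: 15 tert-butyl(4-ethynylphenoxy)dimethylsilane, via lithium acetylide 14 (not isolated)
Conditions: n-BuLi (2.1 equiv), THF, −78 °C; aq. NH4Cl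
Reagents that add atoms: none
Why: Second stage of the Corey–Fuchs homologation: bromine–lithium exchange and Fritsch–Buttenberg–Wiechell-type loss of LiBr give the alkyne, which is held as its acetylide until the quench; the aryl silyl ether is stable to n-BuLi at −78 °C.

Step 10
Reactants: 15 tert-butyl(4-ethynylphenoxy)dimethylsilane; 10 2-(allyloxy)-4-[(tert-butyldimethylsilyl)oxy]-6-methoxy-3-(3-methylbut-2-en-1-yl)benzaldehyde
Product: 18 (R,E)-1-{2-(allyloxy)-4-[(tert-butyldimethylsilyl)oxy]-6-methoxy-3-(3-methylbut-2-en-1-yl)phenyl}-3-{4-[(tert-butyldimethylsilyl)oxy]phenyl}prop-2-en-1-ol, via alkenylzirconocene chloride 16 (not isolated), via alkenylmethylzinc 17 (not isolated)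
Conditions: Cp2Zr(H)Cl, CH2Cl2, rt; Me2Zn, toluene, −65 °C; (+)-MIB [(2R)-3-exo-morpholinoisoborneol, 10 mol %], 10, −30 → 0 °C; aq. NH4Cl
Reagents that add atoms: none
Why: syn-Hydrozirconation of the terminal alkyne puts the metal on the terminal carbon and fixes the E geometry; transmetalation to zinc gives 17, which adds to the aldehyde in an amino-alcohol-catalysed asymmetric alkenylzinc 1,2-addition. (+)-MIB, the antipode of the ligand that sends ethyl to the Si face of benzaldehyde, should direct the alkenyl group to the Re face and give the (R)-carbinol, the future C4. Any shortfall in enantiomeric purity is corrected in step 11, which consumes only the matched enantiomer.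

Step 11
Reactants: 18 (R,E)-1-{2-(allyloxy)-4-[(tert-butyldimethylsilyl)oxy]-6-methoxy-3-(3-methylbut-2-en-1-yl)phenyl}-3-{4-[(tert-butyldimethylsilyl)oxy]phenyl}prop-2-en-1-ol
Product: 19 (S)-{2-(allyloxy)-4-[(tert-butyldimethylsilyl)oxy]-6-methoxy-3-(3-methylbut-2-en-1-yl)phenyl}[(2S,3S)-3-{4-[(tert-butyldimethylsilyl)oxy]phenyl}oxiran-2-yl]methanol
Conditions: Ti(OiPr)4 (0.2 equiv), L-(+)-DIPT (0.25 equiv), t-BuOOH (0.95 equiv, in decane), 4 Å MS, CH2Cl2, −20 °C; sat. aq. Na2SO4, Et2O, filtration
Reagents that add atoms: tert-butyl hydroperoxide, CC(C)(C)OO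
Why: The C4 alkoxide and the hydroperoxide exchange onto the Ti(OiPr)4/tartrate complex (tetravalent titanium), and the activated peroxide oxygen is passed to the neighbouring C2=C3 bond; the closest known reaction is the Sharpless asymmetric epoxidation of secondary (E)-allylic alcohols in its kinetic-resolution, matched sense. The oxirane is closed by concerted transfer of one oxygen atom to both alkene carbons, a [2+1] addition and not a chain cyclisation, so the E geometry is carried into a trans-epoxide. The configurations at C2 and C3 are set by the tartrate: the L-(+) ligand delivers oxygen to the face that gives (2S,3S)-epoxides from (E)-allylic alcohols. The relation of C3 to C4 is set by the pairing of ligand and carbinol: in the (R)-alcohol the carbinol hydrogen, not the aryl group, points toward the tartrate ester in the loaded complex, which is the fast-reacting arrangement and leads to the erythro epoxy alcohol. The step needs chemoselectivity over the prenyl and allyl alkenes, and this is secured because only C2=C3 sits next to a hydroxyl that can bind titanium, and it is also the most electron-rich 1,2-disubstituted alkene. It also needs discrimination between the enantiomers of 18; with slightly less than one equivalent of oxidant, the mismatched (S)-alcohol should be left behind. Molecular sieves, a catalytic titanium loading, low temperature and a non-acidic work-up are chosen to keep the aryl epoxide and the ionisable C4 carbinol intact.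

Step 12
Reactants: 19 (S)-{2-(allyloxy)-4-[(tert-butyldimethylsilyl)oxy]-6-methoxy-3-(3-methylbut-2-en-1-yl)phenyl}[(2S,3S)-3-{4-[(tert-butyldimethylsilyl)oxy]phenyl}oxiran-2-yl]methanol
Product: 20 (S)-{4-[(tert-butyldimethylsilyl)oxy]-2-hydroxy-6-methoxy-3-(3-methylbut-2-en-1-yl)phenyl}[(2S,3S)-3-{4-[(tert-butyldimethylsilyl)oxy]phenyl}oxiran-2-yl]methanol
Conditions: Pd(PPh3)4 (5 mol %), N-methylaniline, THF, rt
Reagents that add atoms: none
Why: Zerovalent palladium ionises only the aryl allyl ether (Tsuji–Trost-type deallylation) and the allyl fragment is trapped by the weakly basic amine; the silyl ethers, the epoxide, the prenyl group and the C4 carbinol offer palladium no leaving group. The medium is neither acidic nor strongly basic, so the epoxide should stay closed until step 13.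

Step 13
Reactants: 20 (S)-{4-[(tert-butyldimethylsilyl)oxy]-2-hydroxy-6-methoxy-3-(3-methylbut-2-en-1-yl)phenyl}[(2S,3S)-3-{4-[(tert-butyldimethylsilyl)oxy]phenyl}oxiran-2-yl]methanol
Product: 21 (2R,3S,4S)-7-[(tert-butyldimethylsilyl)oxy]-2-{4-[(tert-butyldimethylsilyl)oxy]phenyl}-5-methoxy-8-(3-methylbut-2-en-1-yl)chromane-3,4-diol
Conditions: PPTS (10 mol %), CH2Cl2, 0 °C
Reagents that add atoms: none
Why: Mild Brønsted acid activates the epoxide and the C8a phenol attacks C2, the benzylic terminus stabilised by ring B, in a 6-endo opening (the acid-catalysed intramolecular epoxide opening used for flavan-3-ols) in preference to 5-exo attack at C3. Attack anti to the breaking C2–O bond inverts C2 and gives the 2,3-trans ring with both substituents equatorial, which is also the outcome favoured if the opening has some cationic character. C3 and C4 are untouched, so the cis-3,4-diol is carried over from the erythro epoxy alcohol.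

Step 14
Reactants: 21 (2R,3S,4S)-7-[(tert-butyldimethylsilyl)oxy]-2-{4-[(tert-butyldimethylsilyl)oxy]phenyl}-5-methoxy-8-(3-methylbut-2-en-1-yl)chromane-3,4-diol
Product: 22 5-O-methyl-8-prenylafzelechin-4β-ol [(2R,3S,4S)-2-(4-hydroxyphenyl)-5-methoxy-8-(3-methylbut-2-en-1-yl)chromane-3,4,7-triol]
Conditions: TBAF, AcOH (1:1), THF, 0 °C
Reagents that add atoms: none
Why: Fluoride cleaves both aryl silyl ethers; buffering with acetic acid keeps the medium too weakly basic to open ring C through the ring B phenoxide and too weakly acidic to ionise the C4 carbinol.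

## Compound list

1 | 5-methoxyresorcinol (5-methoxybenzene-1,3-diol) | COc1cc(O)cc(O)c1 | starting material
2 | 1-methoxy-3,5-bis(methoxymethoxy)benzene | COCOc1cc(OC)cc(OCOC)c1 | intermediate
3 | prenyl bromide (1-bromo-3-methylbut-2-ene) | CC(C)=CCBr | starting material
4 | [4-methoxy-2,6-bis(methoxymethoxy)phenyl]lithium | [Li]c1c(OCOC)cc(OC)cc1OCOC | intermediate
5 | 5-methoxy-1,3-bis(methoxymethoxy)-2-(3-methylbut-2-en-1-yl)benzene | COCOc1cc(OC)cc(OCOC)c1CC=C(C)C | intermediate
6 | [6-methoxy-2,4-bis(methoxymethoxy)-3-(3-methylbut-2-en-1-yl)phenyl]lithium | [Li]c1c(OC)cc(OCOC)c(CC=C(C)C)c1OCOC | intermediate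
7 | 6-methoxy-2,4-bis(methoxymethoxy)-3-(3-methylbut-2-en-1-yl)benzaldehyde | COCOc1cc(OC)c(C=O)c(OCOC)c1CC=C(C)C | intermediate
8 | 2,4-dihydroxy-6-methoxy-3-(3-methylbut-2-en-1-yl)benzaldehyde | COc1cc(O)c(CC=C(C)C)c(O)c1C=O | intermediate
9 | 4-[(tert-butyldimethylsilyl)oxy]-2-hydroxy-6-methoxy-3-(3-methylbut-2-en-1-yl)benzaldehyde | COc1cc(O[Si](C)(C)C(C)(C)C)c(CC=C(C)C)c(O)c1C=O | intermediate
10 | 2-(allyloxy)-4-[(tert-butyldimethylsilyl)oxy]-6-methoxy-3-(3-methylbut-2-en-1-yl)benzaldehyde | COc1cc(O[Si](C)(C)C(C)(C)C)c(CC=C(C)C)c(OCC=C)c1C=O | intermediate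
11 | 4-hydroxybenzaldehyde | O=Cc1ccc(O)cc1 | starting material
12 | 4-[(tert-butyldimethylsilyl)oxy]benzaldehyde | O=Cc1ccc(O[Si](C)(C)C(C)(C)C)cc1 | intermediate
13 | tert-butyl[4-(2,2-dibromovinyl)phenoxy]dimethylsilane | BrC(Br)=Cc1ccc(O[Si](C)(C)C(C)(C)C)cc1 | intermediate
14 | lithium {4-[(tert-butyldimethylsilyl)oxy]phenyl}acetylide | [Li]C#Cc1ccc(O[Si](C)(C)C(C)(C)C)cc1 | intermediate
15 | tert-butyl(4-ethynylphenoxy)dimethylsilane | C#Cc1ccc(O[Si](C)(C)C(C)(C)C)cc1 | intermediate
16 | chlorobis(cyclopentadienyl)[(E)-2-{4-[(tert-butyldimethylsilyl)oxy]phenyl}vinyl]zirconium | Cl[Zr](/C=C/c1ccc(O[Si](C)(C)C(C)(C)C)cc1)(C1C=CC=C1)C1C=CC=C1 | intermediate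
17 | [(E)-2-{4-[(tert-butyldimethylsilyl)oxy]phenyl}vinyl](methyl)zinc | C[Zn]/C=C/c1ccc(O[Si](C)(C)C(C)(C)C)cc1 | intermediate
18 | (R,E)-1-{2-(allyloxy)-4-[(tert-butyldimethylsilyl)oxy]-6-methoxy-3-(3-methylbut-2-en-1-yl)phenyl}-3-{4-[(tert-butyldimethylsilyl)oxy]phenyl}prop-2-en-1-ol | COc1cc(O[Si](C)(C)C(C)(C)C)c(CC=C(C)C)c(OCC=C)c1[C@H](O)/C=C/c1ccc(O[Si](C)(C)C(C)(C)C)cc1 | intermediate
19 | (S)-{2-(allyloxy)-4-[(tert-butyldimethylsilyl)oxy]-6-methoxy-3-(3-methylbut-2-en-1-yl)phenyl}[(2S,3S)-3-{4-[(tert-butyldimethylsilyl)oxy]phenyl}oxiran-2-yl]methanol | COc1cc(O[Si](C)(C)C(C)(C)C)c(CC=C(C)C)c(OCC=C)c1[C@H](O)[C@@H]2O[C@H]2c1ccc(O[Si](C)(C)C(C)(C)C)cc1 | intermediate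
20 | (S)-{4-[(tert-butyldimethylsilyl)oxy]-2-hydroxy-6-methoxy-3-(3-methylbut-2-en-1-yl)phenyl}[(2S,3S)-3-{4-[(tert-butyldimethylsilyl)oxy]phenyl}oxiran-2-yl]methanol | COc1cc(O[Si](C)(C)C(C)(C)C)c(CC=C(C)C)c(O)c1[C@H](O)[C@@H]2O[C@H]2c1ccc(O[Si](C)(C)C(C)(C)C)cc1 | intermediate
21 | (2R,3S,4S)-7-[(tert-butyldimethylsilyl)oxy]-2-{4-[(tert-butyldimethylsilyl)oxy]phenyl}-5-methoxy-8-(3-methylbut-2-en-1-yl)chromane-3,4-diol | COc1cc(O[Si](C)(C)C(C)(C)C)c(CC=C(C)C)c2c1[C@H](O)[C@H](O)[C@@H](c1ccc(O[Si](C)(C)C(C)(C)C)cc1)O2 | intermediate
22 | 5-O-methyl-8-prenylafzelechin-4β-ol, (2R,3S,4S)-2-(4-hydroxyphenyl)-5-methoxy-8-(3-methylbut-2-en-1-yl)chromane-3,4,7-triol | COc1cc(O)c(CC=C(C)C)c2c1[C@H](O)[C@H](O)[C@@H](c1ccc(O)cc1)O2 | target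

## Step count and least certain steps

Total: 14 steps. Longest linear sequence: 11 steps (steps 1–6 and 10–14). The ring B branch (steps 7–9) has 3 steps before the coupling.

**Step 11 (key step).** The most likely failures are these:
- Ionisation of the C4 carbinol by the Lewis-acidic titanium. The carbinol is benzylic to the trioxygenated ring A and allylic to a styrene, so C4 could scramble or the alcohol could transpose.
- Opening of the new para-silyloxyphenyl epoxide at C2 by isopropanol, tartrate or hydroperoxide during a long reaction.
- Slow or poorly discriminating oxygen transfer, because the carbinol substituent is a di-ortho-substituted aryl group whose allyloxy oxygen may also bind titanium.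

Fallback: setting out from 18 of any enantiomeric purity, oxidation with MnO2 gives the enone (E)-1-{2-(allyloxy)-4-[(tert-butyldimethylsilyl)oxy]-6-methoxy-3-prenylphenyl}-3-{4-[(tert-butyldimethylsilyl)oxy]phenyl}prop-2-en-1-one F1. Nucleophilic Juliá–Colonna epoxidation (poly-L-leucine, urea–hydrogen peroxide, DBU, THF) attacks only the electron-poor enone alkene and should give the (2R,3S)-epoxy ketone F2. Chelation-controlled reduction with Zn(BH4)2 is expected to give the erythro alcohol, returning to the route at 19.

**Step 10.** The di-ortho-alkoxy aldehyde may be too unreactive toward the alkenylzinc. The ligand-free background addition, promoted by the zirconium by-product, would then lower the enantiomeric purity, and methyl transfer from zinc could compete. Fallback: from 15 and 10, a zinc acetylide addition under a dinuclear zinc–ProPhenol catalyst (Me2Zn, with the ligand enantiomer chosen for Re-face delivery) gives the propargylic alcohol (R)-1-{2-(allyloxy)-4-[(tert-butyldimethylsilyl)oxy]-6-methoxy-3-prenylphenyl}-3-{4-[(tert-butyldimethylsilyl)oxy]phenyl}prop-2-yn-1-ol F3. Hydroxyl-directed trans-hydroalumination with NaAlH2(OCH2CH2OMe)2 in THF at 0 °C then returns to the route at 18.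

**Step 13.** The acid may open the epoxide through a free benzylic cation, losing stereospecificity at C2. It may also allow 5-exo attack at C3, or ionise the C4 hydroxyl of the product. Fallback: setting out from 20, unbuffered TBAF in THF removes both silyl groups to give the epoxy triphenol F4. Its ring B phenoxide opens the epoxide to the para-quinone methide F5, and the C8a oxygen adds to C2 under thermodynamic preference for the 2,3-trans ring. This returns to the route directly at 22 and by-passes 21.

**Step 3.** Deprotonation of the doubly activated (benzylic and allylic) CH2 of the prenyl group may compete with ring metalation. Fallback: setting out from 5, bromination of the free ring position with N-bromosuccinimide (MeCN, −20 °C) gives 2-bromo-1-methoxy-3,5-bis(methoxymethoxy)-4-(3-methylbut-2-en-1-yl)benzene F6. Bromine–lithium exchange with t-BuLi at −78 °C outruns any deprotonation and generates the same aryllithium 6, and formylation as before returns to the route at 7.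

**Step 4.** During acetal cleavage a flanking phenol may add to the protonated prenyl alkene, closing a dimethylchroman ring. Fallback: setting out from 1, Vilsmeier–Haack formylation (POCl3, DMF, then aqueous hydrolysis) gives 2,4-dihydroxy-6-methoxybenzaldehyde F7, which may need separation from its regioisomer. C-Prenylation of its phenoxide with 3 in aqueous KOH at the carbon between the two hydroxyls returns to the route at 8. This path is shorter and acid-free but is expected to be less regioselective.

Further compounds

F1 | step 11 | (E)-1-{2-(allyloxy)-4-[(tert-butyldimethylsilyl)oxy]-6-methoxy-3-(3-methylbut-2-en-1-yl)phenyl}-3-{4-[(tert-butyldimethylsilyl)oxy]phenyl}prop-2-en-1-one | COc1cc(O[Si](C)(C)C(C)(C)C)c(CC=C(C)C)c(OCC=C)c1C(=O)/C=C/c1ccc(O[Si](C)(C)C(C)(C)C)cc1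
F2 | step 11 | {2-(allyloxy)-4-[(tert-butyldimethylsilyl)oxy]-6-methoxy-3-(3-methylbut-2-en-1-yl)phenyl}[(2R,3S)-3-{4-[(tert-butyldimethylsilyl)oxy]phenyl}oxiran-2-yl]methanone | COc1cc(O[Si](C)(C)C(C)(C)C)c(CC=C(C)C)c(OCC=C)c1C(=O)[C@@H]2O[C@H]2c1ccc(O[Si](C)(C)C(C)(C)C)cc1
F3 | step 10 | (R)-1-{2-(allyloxy)-4-[(tert-butyldimethylsilyl)oxy]-6-methoxy-3-(3-methylbut-2-en-1-yl)phenyl}-3-{4-[(tert-butyldimethylsilyl)oxy]phenyl}prop-2-yn-1-ol | COc1cc(O[Si](C)(C)C(C)(C)C)c(CC=C(C)C)c(OCC=C)c1[C@H](O)C#Cc1ccc(O[Si](C)(C)C(C)(C)C)cc1
F4 | step 13 | (S)-[2,4-dihydroxy-6-methoxy-3-(3-methylbut-2-en-1-yl)phenyl][(2S,3S)-3-(4-hydroxyphenyl)oxiran-2-yl]methanol | COc1cc(O)c(CC=C(C)C)c(O)c1[C@H](O)[C@@H]2O[C@H]2c1ccc(O)cc1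
F5 | step 13 | 4-{(2R,3S)-3-[2,4-dihydroxy-6-methoxy-3-(3-methylbut-2-en-1-yl)phenyl]-2,3-dihydroxypropylidene}cyclohexa-2,5-dien-1-one | COc1cc(O)c(CC=C(C)C)c(O)c1[C@H](O)[C@H](O)C=C1C=CC(=O)C=C1
F6 | step 3 | 2-bromo-1-methoxy-3,5-bis(methoxymethoxy)-4-(3-methylbut-2-en-1-yl)benzene | COCOc1cc(OC)c(Br)c(OCOC)c1CC=C(C)C
F7 | step 4 | 2,4-dihydroxy-6-methoxybenzaldehyde | COc1cc(O)cc(O)c1C=O
A1 | alternative 1 | 1-methoxy-7-methyl-1,3-bis(trimethylsilyloxy)octa-1,3,6-triene | COC(O[Si](C)(C)C)=CC(O[Si](C)(C)C)=CCC=C(C)C
A2 | alternative 1 | (2R,3R)-5-bromo-3-[(tert-butyldimethylsilyl)oxy]-2-{4-[(triisopropylsilyl)oxy]phenyl}-2,3-dihydro-4H-pyran-4-one | O=C1C(Br)=CO[C@H](c2ccc(O[Si](C(C)C)(C(C)C)C(C)C)cc2)[C@H]1O[Si](C)(C)C(C)(C)C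
A3 | alternative 1 | (2R,3R)-3-[(tert-butyldimethylsilyl)oxy]-7-hydroxy-5-methoxy-8-(3-methylbut-2-en-1-yl)-2-{4-[(triisopropylsilyl)oxy]phenyl}chroman-4-one | COc1cc(O)c(CC=C(C)C)c2c1C(=O)[C@H](O[Si](C)(C)C(C)(C)C)[C@@H](c1ccc(O[Si](C(C)C)(C(C)C)C(C)C)cc1)O2
A4 | alternative 2 | 3-[(tert-butyldimethylsilyl)oxy]-5-methoxy-6-(methoxymethylidene)-2-(3-methylbut-2-en-1-yl)cyclohexa-2,4-dien-1-one | COC=C1C(=O)C(CC=C(C)C)=C(O[Si](C)(C)C(C)(C)C)C=C1OC
A5 | alternative 2 | (E)-2-{4-[(tert-butyldimethylsilyl)oxy]phenyl}vinyl acetate | CC(=O)O/C=C/c1ccc(O[Si](C)(C)C(C)(C)C)cc1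
A6 | alternative 2 | (2R,3S,4S)-7-[(tert-butyldimethylsilyl)oxy]-2-{4-[(tert-butyldimethylsilyl)oxy]phenyl}-4,5-dimethoxy-8-(3-methylbut-2-en-1-yl)chroman-3-yl acetate | COc1cc(O[Si](C)(C)C(C)(C)C)c(CC=C(C)C)c2c1[C@H](OC)[C@H](OC(C)=O)[C@@H](c1ccc(O[Si](C)(C)C(C)(C)C)cc1)O2
A7 | alternative 3 | {(4R,5S)-5-[2,4-bis[(tert-butyldimethylsilyl)oxy]-6-methoxy-3-(3-methylbut-2-en-1-yl)phenyl]-2-oxo-1,3-dioxolan-4-yl}{4-[(tert-butyldimethylsilyl)oxy]phenyl}methyl acetate (configuration at the acetate carbon immaterial) | COc1cc(O[Si](C)(C)C(C)(C)C)c(CC=C(C)C)c(O[Si](C)(C)C(C)(C)C)c1[C@@H]3OC(=O)O[C@@H]3C(OC(C)=O)c1ccc(O[Si](C)(C)C(C)(C)C)cc1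
A8 | alternative 3 | (4S,5R)-4-[2,4-dihydroxy-6-methoxy-3-(3-methylbut-2-en-1-yl)phenyl]-5-[(4-oxocyclohexa-2,5-dien-1-ylidene)methyl]-1,3-dioxolan-2-one | COc1cc(O)c(CC=C(C)C)c(O)c1[C@@H]3OC(=O)O[C@@H]3C=C1C=CC(=O)C=C1
A9 | alternative 3 | 3,4-O-carbonyl derivative of the target, (2R,3R,4S)-configured cyclic carbonate of 22 | COc1cc(O)c(CC=C(C)C)c2c1[C@@H]3OC(=O)O[C@@H]3[C@@H](c1ccc(O)cc1)O2
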